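The plan rests on cutting the C18–O bond of a 6α,18-ether. C4 of the target is a labdane gem-dimethyl carbon whose equatorial α-methyl (C18) is oxidised, and this methyl lies peri to the equatorial C6 oxygen across C5 of the trans-fused rings A and B. In one operation the C6 alkoxy radical of a larixol-derived bisnor ketone removes a C18 hydrogen and closes a tetrahydrofuran, making C4 stereogenic. The precursor carries one free hydroxyl (C6); the C8 hydroxyl and the C13 ketone are locked together as an internal methyl ketal. The side chain follows by asymmetric epoxidation, perhydrolysis with inversion at C13, and butenolide annulation.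

Key step: step 5

Numbering: labdane numbering for the core and C11 to C13 (C17 methyl on C8, C18 equatorial α-substituent on C4, C19 axial β-methyl on C4, C20 methyl on C10). From compound 17 on, C14 is the former acetyl methyl carbon, C14=C15 is the side-chain alkene and C16 is the lactone carbon bearing the ring oxygen.

Assumption: the ketal carbon C13 of 7 to 11 is drawn as the anomerically favoured epimer (methoxy axial), either epimer being serviceable; in step 15 "(R,R)" stands for the ProPhenol enantiomer that delivers the alkyne to the Re face of the aldehyde, its antipode being used if the sense of induction is the opposite.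

Step 1
Reactants: 1 larixol
Product: 2 8α,17-epoxylarixol (8α,17-epoxy-(13S)-labd-14-ene-6α,13-diol)
Conditions: mCPBA (1.05 equiv), NaHCO3, CH2Cl2, 0 °C
Reagents that add atoms: mCPBA, O=C(OO)c1cccc(Cl)c1
Why: Prilezhaev epoxidation should select the electron-richer 1,1-disubstituted C8=C17 alkene over the monosubstituted vinyl group, and the peracid should approach the α face, away from the axial C10 methyl and guided by hydrogen bonding to the homoallylic 6α-hydroxyl, which sets C8 with oxygen α.

Step 2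
Reactants: 2 8α,17-epoxylarixol
Product: 3 (13S)-labd-14-ene-6α,8α,13-triol
Conditions: LiAlH4, THF, reflux
Reagents that add atoms: none
Why: SN2 hydride opening of the spiro-epoxide at the unhindered primary C17 should leave the 8α C–O bond untouched, so that C8 carries an equatorial α-hydroxyl and an axial β-methyl.

Step 3
Reactants: 3 (13S)-labd-14-ene-6α,8α,13-triol
Product: 6 6α,8α-dihydroxy-14,15-dinorlabdan-13-one, via pentaol 4 (not isolated), via hydroxy aldehyde 5 (not isolated)
Conditions: K2OsO4·2H2O (2 mol%), NaIO4 (4 equiv), 2,6-lutidine, dioxane/H2O, rt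
Reagents that add atoms: none
Why: Lemieux–Johnson oxidation, in which dihydroxylation of the only remaining alkene and twofold periodate glycol cleavage of the 13,14,15-triol unit should excise C14 and C15 and leave the C13 methyl ketone, the ring hydroxyls having no vicinal partner.

Step 4
Reactants: 6 6α,8α-dihydroxy-14,15-dinorlabdan-13-one
Product: 7 (13S)-13-methoxy-8α,13-epoxy-14,15-dinorlabdan-6α-ol (internal methyl ketal)
Conditions: MeOH (5 equiv), PPTS (5 mol%), 4 Å MS, CH2Cl2, rt
Reagents that add atoms: methanol, CO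
Why: Acid-catalysed ketalisation, in which the 8α-hydroxyl adds to the C13 ketone to give a trans-fused six-membered hemiketal whose oxocarbenium ion is captured by methanol (methoxy axial through the anomeric effect), masks the tertiary hydroxyl and the ketone in one operation and leaves the C6 hydroxyl as the only free one.

Step 5
Reactants: 7 internal methyl ketal
Product: 10 (13S)-13-methoxy-6α,18:8α,13-diepoxy-14,15-dinorlabdane (C18 α on C4), via C6 hypoiodite 8 (not isolated), via 18-iodo alcohol 9 (not isolated)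
Conditions: PhI(OAc)2 (1.6 equiv), I2 (1.0 equiv), cyclohexane, visible light (tungsten lamp), 40 °C
Reagents that add atoms: none
Why: PhI(OAc)2 and I2 give acetyl hypoiodite, which converts the only free hydroxyl into the C6 hypoiodite 8; light cleaves the O–I bond, the alkoxy radical takes a hydrogen from C18 through a six-membered transition state (1,5-hydrogen transfer), and the C18 radical is trapped by iodine to give 9. The closest known reaction type is the Suárez hypoiodite cyclisation of alcohols onto δ-methyl groups, as in the conversion of 6β-hydroxy steroids into 6β,19-ethers. The tetrahydrofuran closes by 5-exo-tet displacement of iodide from C18 by the C6 oxygen. C4 becomes stereogenic because only the equatorial 4α-methyl is oxidised: the C6–O and C4–C18 bonds are both equatorial and parallel across C5 (about 2.5 to 3 Å apart), whereas the axial methyls on C4 and C10 lie on the opposite face. The step needs hydrogen transfer to win over β-scission of C5–C6 and over attack at other C–H bonds; the rigid trans-decalin holds C18 against the radical, and the C8 oxygen is tied up in the ketal, so that no second alkoxy radical can form.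

Step 6
Reactants: 10 6α,18-ether
Product: 12 8α-hydroxy-13-oxo-14,15-dinorlabdan-18,6α-olide, via lactone ketal 11 (not isolated)
Conditions: RuCl3·xH2O (5 mol%), NaIO4 (4 equiv), EtOAc/MeCN/H2O, rt; then 1 M HCl, THF, rt
Reagents that add atoms: sodium periodate (oxygen source for RuO4), [Na+].[O-]I(=O)(=O)=O; water, O
Why: RuO4 oxidation of a cyclic ether to a lactone should occur at C18, the only ether methylene (the ketal ring has no α C–H and the C6 methine is more shielded), and the acid work-up then hydrolyses the mixed ketal to the hydroxy ketone.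

Step 7
Reactants: 12 lactone hydroxy ketone
Product: 14 methyl 6α,8α-dihydroxy-13-oxo-14,15-dinorlabdan-18-oate, via lithium carboxylate 13 (not isolated)
Conditions: LiOH·H2O (3 equiv), THF/MeOH/H2O, 50 °C; evaporate; MeI (5 equiv), DMF, rt
Reagents that add atoms: lithium hydroxide, [Li+].[OH-]; iodomethane, CI
Why: Saponification opens the lactone irreversibly, and SN2 O-alkylation of the carboxylate salt with iodomethane, without any acidification, should give the methyl ester before the C6 hydroxyl can relactonise.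

Step 8
Reactants: 14 dihydroxy keto ester
Product: 15 methyl 13-oxo-6α,8α-bis(triethylsilyloxy)-14,15-dinorlabdan-18-oate
Conditions: TESOTf (3 equiv), 2,6-lutidine (5 equiv), CH2Cl2, −78 to 0 °C
Reagents that add atoms: triethylsilyl triflate, CC[Si](CC)(CC)OS(=O)(=O)C(F)(F)F
Why: Silylation with the silyl triflate should cap both the hindered secondary C6 hydroxyl and the tertiary C8 hydroxyl, which blocks relactonisation and any later attack of the C8 oxygen on C13, while at low temperature the ketone is not enol-silylated.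

Step 9
Reactants: 15 bis-silyl keto ester
Product: 17 terminal alkyne (acetyl group of 15 converted into ethynyl, C13≡C14), via enol phosphate 16 (not isolated)
Conditions: LDA (1.1 equiv), THF, −78 °C; ClP(O)(OEt)2, −78 °C to rt; then LDA (2.5 equiv), −78 °C to rt
Reagents that add atoms: none
Why: Kinetic deprotonation at the methyl group, O-phosphorylation and base-induced elimination of the terminal enol phosphate (Negishi alkyne synthesis from methyl ketones) should give the terminal alkyne, the ester on quaternary C4 having no α-hydrogen.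

Step 10
Reactants: 17 terminal alkyne
Product: 19 (13E)-allylic alcohol (C13 methyl, C15 hydroxymethyl), via alkenylalane 18 (not isolated)
Conditions: Me3Al (3 equiv), Cp2ZrCl2 (0.25 equiv), CH2Cl2, 0 °C to rt; evaporate; n-BuLi, THF, −78 °C; (CH2O)n, rt
Reagents that add atoms: trimethylaluminium, C[Al](C)C; paraformaldehyde (as formaldehyde), C=O
Why: Zirconium-catalysed syn-carboalumination (Negishi) places methyl on C13 and aluminium on terminal C14, and hydroxymethylation of the derived alanate with retention should give the E-trisubstituted allylic alcohol as a single geometric isomer.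

Step 11
Reactants: 19 (13E)-allylic alcohol
Product: 20 (13S,14S)-13,14-epoxy-15-ol
Conditions: Ti(OiPr)4 (10 mol%), L-(+)-diisopropyl tartrate (12 mol%), t-BuOOH, 4 Å MS, CH2Cl2, −20 °C
Reagents that add atoms: tert-butyl hydroperoxide, CC(C)(C)OO
Why: Katsuki–Sharpless asymmetric epoxidation of a geraniol-type E-allylic alcohol is reagent-controlled, and the L-tartrate catalyst should deliver oxygen to the face that gives the 13S,14S epoxide, the remote ring stereocentres having no influence.

Step 12
Reactants: 20 (13S,14S)-epoxy alcohol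
Product: 21 (13R,14S)-13-hydroperoxy-14,15-diol
Conditions: anhydrous H2O2 in Et2O (10 equiv), H3PMo12O40 (3 mol%), Et2O, 0 °C to rt
Reagents that add atoms: hydrogen peroxide, OO
Why: Acid-catalysed perhydrolysis of a trisubstituted epoxide, in which hydrogen peroxide should attack the tertiary carbon C13 from the rear with inversion (borderline SN2), converts the 13S C–O bond into the 13R hydroperoxide, while the silyl ether keeps the C8 oxygen from competing.

Step 13
Reactants: 21 hydroperoxy diol; 22 (triphenylphosphoranylidene)acetaldehyde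
Product: 24 (13R,14E)-13-hydroperoxy enal (C16 aldehyde), via hydroperoxy aldehyde 23 (not isolated)
Conditions: NaIO4 (1.5 equiv), THF/pH 7 buffer, 0 °C; extract; then 22 (1.5 equiv), CH2Cl2, 0 °C to rt
Reagents that add atoms: none
Why: Periodate glycol cleavage of the 14,15-diol (the hydroperoxide is inert to periodate) gives a non-enolisable aldehyde with quaternary C13 intact, and Wittig olefination with the stabilised ylide should give the E-enal.

Step 14
Reactants: 24 hydroperoxy enal
Product: 25 enal 2-methoxyprop-2-yl peroxyketal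
Conditions: 2-methoxypropene (3 equiv), PPTS (5 mol%), CH2Cl2, 0 °C
Reagents that add atoms: 2-methoxypropene, COC(C)=C
Why: Acid-catalysed addition of the hydroperoxide to the enol ether gives a base-stable peroxyketal, which shields the acidic O–O–H from the organometallic reagents of the next two steps.

Step 15
Reactants: 25 peroxyketal enal; 26 methyl propiolate
Product: 27 (13R,16S)-propargylic alcohol (methyl 4-hydroxy-2-ynoate unit at C16)
Conditions: (R,R)-ProPhenol (20 mol%), Me2Zn (3 equiv), 26 (3 equiv), toluene, 4 °C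
Reagents that add atoms: none
Why: Dinuclear zinc–ProPhenol-catalysed asymmetric alkynylation of an enal, in which the zinc acetylide of 26 should add 1,2 to the Re face of the aldehyde under catalyst control, sets C16 as S.

Step 16
Reactants: 27 propargylic alcohol
Product: 29 protected butenolide (13-peroxyketal, 6α,8α-bis-triethylsilyl ether of the target), via hydroxy Z-enoate 28 (not isolated)
Conditions: MeLi, CuI (Me2CuLi, 3 equiv), THF, −78 °C; aq. NH4Cl, −78 °C to rt
Reagents that add atoms: lithium dimethylcuprate, [Li+].C[Cu-]C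
Why: Syn conjugate addition of the Gilman cuprate to the ynoate puts methyl on the β-carbon cis to the new α-hydrogen, so the ester stands cis to the C16 carbinol (Z-enoate) and the C16 alkoxide closes the butenolide by lactonisation without touching the C16 stereocentre.

Step 17
Reactants: 29 protected butenolide
Product: 30 target CNP0128148.1
Conditions: aq. HF (48%), MeCN, 0 °C to rt
Reagents that add atoms: none
Why: Acidic fluoride should cleave both triethylsilyl ethers and hydrolyse the peroxyketal (acetal hydrolysis) in one operation, under conditions too mild to ionise the tertiary allylic hydroperoxide or to epimerise the butenolide.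

Compound list
1 | larixol, (13S)-labda-8(17),14-diene-6α,13-diol | CC1(C)CCC[C@@]2(C)[C@H]1[C@@H](O)CC(=C)[C@@H]2CC[C@](C)(O)C=C | starting material
2 | 8α,17-epoxy-(13S)-labd-14-ene-6α,13-diol | CC1(C)CCC[C@@]2(C)[C@H]1[C@@H](O)C[C@@]3(OC3)[C@@H]2CC[C@](C)(O)C=C | intermediate
3 | (13S)-labd-14-ene-6α,8α,13-triol | CC1(C)CCC[C@@]2(C)[C@H]1[C@@H](O)C[C@@](C)(O)[C@@H]2CC[C@](C)(O)C=C | intermediate
4 | labdane-6α,8α,13,14,15-pentaol (C14 epimers, not isolated) | CC1(C)CCC[C@@]2(C)[C@H]1[C@@H](O)C[C@@](C)(O)[C@@H]2CC[C@](C)(O)C(O)CO | intermediate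
5 | 6α,8α,13-trihydroxy-15-norlabdan-14-al (not isolated) | CC1(C)CCC[C@@]2(C)[C@H]1[C@@H](O)C[C@@](C)(O)[C@@H]2CC[C@](C)(O)C=O | intermediate
6 | 6α,8α-dihydroxy-14,15-dinorlabdan-13-one | CC1(C)CCC[C@@]2(C)[C@H]1[C@@H](O)C[C@@](C)(O)[C@@H]2CCC(C)=O | intermediate
7 | (13S)-13-methoxy-8α,13-epoxy-14,15-dinorlabdan-6α-ol (key-step precursor) | CC1(C)CCC[C@@]2(C)[C@H]1[C@@H](O)C[C@@](C)(O3)[C@@H]2CC[C@@]3(C)OC | intermediate
8 | C6 hypoiodite of 7 (not isolated) | CC1(C)CCC[C@@]2(C)[C@H]1[C@@H](OI)C[C@@](C)(O3)[C@@H]2CC[C@@]3(C)OC | intermediate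
9 | 18-iodo derivative of 7, iodomethyl α on C4 (not isolated) | IC[C@]1(C)CCC[C@@]2(C)[C@H]1[C@@H](O)C[C@@](C)(O3)[C@@H]2CC[C@@]3(C)OC | intermediate
10 | (13S)-13-methoxy-6α,18:8α,13-diepoxy-14,15-dinorlabdane (key-step product) | C4[C@]1(C)CCC[C@@]2(C)[C@H]1[C@@H](O4)C[C@@](C)(O3)[C@@H]2CC[C@@]3(C)OC | intermediate
11 | (13S)-13-methoxy-8α,13-epoxy-14,15-dinorlabdan-18,6α-olide (not isolated) | O=C4[C@]1(C)CCC[C@@]2(C)[C@H]1[C@@H](O4)C[C@@](C)(O3)[C@@H]2CC[C@@]3(C)OC | intermediate
12 | 8α-hydroxy-13-oxo-14,15-dinorlabdan-18,6α-olide | O=C4[C@]1(C)CCC[C@@]2(C)[C@H]1[C@@H](O4)C[C@@](C)(O)[C@@H]2CCC(C)=O | intermediate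
13 | lithium 6α,8α-dihydroxy-13-oxo-14,15-dinorlabdan-18-oate (not isolated) | [Li+].[O-]C(=O)[C@]1(C)CCC[C@@]2(C)[C@H]1[C@@H](O)C[C@@](C)(O)[C@@H]2CCC(C)=O | intermediate
14 | methyl 6α,8α-dihydroxy-13-oxo-14,15-dinorlabdan-18-oate | COC(=O)[C@]1(C)CCC[C@@]2(C)[C@H]1[C@@H](O)C[C@@](C)(O)[C@@H]2CCC(C)=O | intermediate
15 | methyl 13-oxo-6α,8α-bis(triethylsilyloxy)-14,15-dinorlabdan-18-oate | COC(=O)[C@]1(C)CCC[C@@]2(C)[C@H]1[C@@H](O[Si](CC)(CC)CC)C[C@@](C)(O[Si](CC)(CC)CC)[C@@H]2CCC(C)=O | intermediate
16 | terminal enol diethyl phosphate of 15 (not isolated) | COC(=O)[C@]1(C)CCC[C@@]2(C)[C@H]1[C@@H](O[Si](CC)(CC)CC)C[C@@](C)(O[Si](CC)(CC)CC)[C@@H]2CCC(=C)OP(=O)(OCC)OCC | intermediate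
17 | terminal alkyne, 9β-(but-3-ynyl) side chain, core as in 15 | COC(=O)[C@]1(C)CCC[C@@]2(C)[C@H]1[C@@H](O[Si](CC)(CC)CC)C[C@@](C)(O[Si](CC)(CC)CC)[C@@H]2CCC#C | intermediate
18 | (E)-alkenyl(dimethyl)alane, methyl on C13, aluminium on C14 (not isolated) | COC(=O)[C@]1(C)CCC[C@@]2(C)[C@H]1[C@@H](O[Si](CC)(CC)CC)C[C@@](C)(O[Si](CC)(CC)CC)[C@@H]2CC/C(C)=C/[Al](C)C | intermediate
19 | (13E)-allylic alcohol, 9β-[(E)-5-hydroxy-3-methylpent-3-enyl] side chain | COC(=O)[C@]1(C)CCC[C@@]2(C)[C@H]1[C@@H](O[Si](CC)(CC)CC)C[C@@](C)(O[Si](CC)(CC)CC)[C@@H]2CC/C(C)=C/CO | intermediate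
20 | (13S,14S)-13,14-epoxy-15-ol | COC(=O)[C@]1(C)CCC[C@@]2(C)[C@H]1[C@@H](O[Si](CC)(CC)CC)C[C@@](C)(O[Si](CC)(CC)CC)[C@@H]2CC[C@]3(C)O[C@H]3CO | intermediate
21 | (13R,14S)-13-hydroperoxy-14,15-diol | COC(=O)[C@]1(C)CCC[C@@]2(C)[C@H]1[C@@H](O[Si](CC)(CC)CC)C[C@@](C)(O[Si](CC)(CC)CC)[C@@H]2CC[C@@](C)(OO)[C@@H](O)CO | intermediate
22 | (triphenylphosphoranylidene)acetaldehyde | O=CC=P(c1ccccc1)(c1ccccc1)c1ccccc1 | starting material
23 | (13R)-13-hydroperoxy-14-aldehyde (not isolated) | COC(=O)[C@]1(C)CCC[C@@]2(C)[C@H]1[C@@H](O[Si](CC)(CC)CC)C[C@@](C)(O[Si](CC)(CC)CC)[C@@H]2CC[C@@](C)(OO)C=O | intermediate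
24 | (13R,14E)-13-hydroperoxy-14-en-16-al | COC(=O)[C@]1(C)CCC[C@@]2(C)[C@H]1[C@@H](O[Si](CC)(CC)CC)C[C@@](C)(O[Si](CC)(CC)CC)[C@@H]2CC[C@@](C)(OO)/C=C/C=O | intermediate
25 | (13R,14E)-13-(2-methoxyprop-2-ylperoxy)-14-en-16-al | COC(=O)[C@]1(C)CCC[C@@]2(C)[C@H]1[C@@H](O[Si](CC)(CC)CC)C[C@@](C)(O[Si](CC)(CC)CC)[C@@H]2CC[C@@](C)(OOC(C)(C)OC)/C=C/C=O | intermediate
26 | methyl propiolate | C#CC(=O)OC | starting material
27 | (13R,14E,16S)-16-hydroxy ynoate (propargylic alcohol) | COC(=O)[C@]1(C)CCC[C@@]2(C)[C@H]1[C@@H](O[Si](CC)(CC)CC)C[C@@](C)(O[Si](CC)(CC)CC)[C@@H]2CC[C@@](C)(OOC(C)(C)OC)/C=C/[C@H](O)C#CC(=O)OC | intermediate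
28 | (13R,14E,16S)-16-hydroxy-(Z)-β-methyl enoate (not isolated) | COC(=O)[C@]1(C)CCC[C@@]2(C)[C@H]1[C@@H](O[Si](CC)(CC)CC)C[C@@](C)(O[Si](CC)(CC)CC)[C@@H]2CC[C@@](C)(OOC(C)(C)OC)/C=C/[C@H](O)/C(C)=C\C(=O)OC | intermediate
29 | protected target: 13-peroxyketal, 6α,8α-bis(triethylsilyl) ether, (16S)-4-methylbutenolide | COC(=O)[C@]1(C)CCC[C@@]2(C)[C@H]1[C@@H](O[Si](CC)(CC)CC)C[C@@](C)(O[Si](CC)(CC)CC)[C@@H]2CC[C@@](C)(OOC(C)(C)OC)/C=C/[C@@H]3OC(=O)C=C3C | intermediate
30 | CNP0128148.1, methyl ester with 6α,8α-diol, (13R)-hydroperoxide, 14E-alkene and (16S)-4-methylbutenolide | COC(=O)[C@]1(C)CCC[C@@]2(C)[C@H]1[C@@H](O)C[C@@](C)(O)[C@@H]2CC[C@](C)(/C=C/[C@@H]1OC(=O)C=C1C)OO | target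

Total steps: 17. Longest linear sequence: 17 steps (1 to 30).

Steps most likely to fail

Step 5. Acetyl hypoiodite may drive a second hypoiodite cycle at C18 (over-oxidation), or the acid it releases may ionise the ketal; both would erode the cyclic ether. The fallback replaces iodine by nitric oxide as the radical trap. It sets out from 7: NOCl in pyridine at −20 °C should give the C6 nitrite ester F1. Photolysis (mercury lamp, Pyrex, benzene) followed by warming in propan-2-ol should give, by the Barton reaction through the same 1,5-hydrogen transfer, the C18 oxime F2. NaNO2 in aqueous acetic acid should cleave the oxime and hydrolyse the ketal, and the freed aldehyde closes onto the C6 hydroxyl to give the lactol F3. Fétizon oxidation (Ag2CO3 on Celite, benzene, reflux) should then give the lactone, and the route is rejoined at 12.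

Step 13. The free α-hydroperoxy aldehyde may fragment to the C13 ketone and formic acid faster than it is olefinated. The fallback masks the hydroperoxide before the aldehyde is generated. It sets out from 20: acetylation (Ac2O, pyridine) should give the epoxy acetate F4, and perhydrolysis as in step 12 the hydroperoxy hydroxy acetate F5. 2-Methoxypropene with PPTS at −20 °C should protect the hydroperoxide in the presence of the hindered secondary hydroxyl to give the peroxyketal acetate F6. K2CO3 in methanol should remove the acetate to give the peroxyketal diol F7, and NaIO4 should then give the protected α-peroxy aldehyde F8. Wittig reaction of F8 with 22 returns to the route at 25.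

Step 16. The cuprate may attack the peroxide (reduction of the O–O bond or SN2' displacement of the allylic peroxy group) in competition with conjugate addition. The fallback builds the butenolide without a carbon nucleophile of copper. It sets out from 25: zinc–ProPhenol alkynylation with trimethylsilylacetylene should give the silyl propargylic alcohol F9, and K2CO3 in methanol the terminal propargylic alcohol F10. Gold-catalysed Markovnikov hydration ((IPr)AuCl, AgSbF6, dioxane/H2O; IPr = 1,3-bis(2,6-diisopropylphenyl)imidazol-2-ylidene) should give the α-hydroxy methyl ketone F11. (Triphenylphosphoranylidene)ketene in toluene at 60 °C should acylate the hydroxyl and close the ring by intramolecular Wittig reaction, and the route is rejoined at 29.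

Further compounds
F1 | step 5 | C6 nitrite ester of 7 | CC1(C)CCC[C@@]2(C)[C@H]1[C@@H](ON=O)C[C@@](C)(O3)[C@@H]2CC[C@@]3(C)OC
F2 | step 5 | (E)-18-oxime of the 6α-ol, ketal as in 7 | O/N=C/[C@]1(C)CCC[C@@]2(C)[C@H]1[C@@H](O)C[C@@](C)(O3)[C@@H]2CC[C@@]3(C)OC
F3 | step 5 | 6α,18-epoxy-8α,18-dihydroxy-14,15-dinorlabdan-13-one (lactol, C18 anomers) | OC4[C@]1(C)CCC[C@@]2(C)[C@H]1[C@@H](O4)C[C@@](C)(O)[C@@H]2CCC(C)=O
F4 | step 13 | 15-acetate of epoxy alcohol 20 | COC(=O)[C@]1(C)CCC[C@@]2(C)[C@H]1[C@@H](O[Si](CC)(CC)CC)C[C@@](C)(O[Si](CC)(CC)CC)[C@@H]2CC[C@]3(C)O[C@H]3COC(C)=O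
F5 | step 13 | (13R,14S)-13-hydroperoxy-14-hydroxy-15-acetate | COC(=O)[C@]1(C)CCC[C@@]2(C)[C@H]1[C@@H](O[Si](CC)(CC)CC)C[C@@](C)(O[Si](CC)(CC)CC)[C@@H]2CC[C@@](C)(OO)[C@@H](O)COC(C)=O
F6 | step 13 | (13R,14S)-13-(2-methoxyprop-2-ylperoxy)-14-hydroxy-15-acetate | COC(=O)[C@]1(C)CCC[C@@]2(C)[C@H]1[C@@H](O[Si](CC)(CC)CC)C[C@@](C)(O[Si](CC)(CC)CC)[C@@H]2CC[C@@](C)(OOC(C)(C)OC)[C@@H](O)COC(C)=O
F7 | step 13 | (13R,14S)-13-(2-methoxyprop-2-ylperoxy)-14,15-diol | COC(=O)[C@]1(C)CCC[C@@]2(C)[C@H]1[C@@H](O[Si](CC)(CC)CC)C[C@@](C)(O[Si](CC)(CC)CC)[C@@H]2CC[C@@](C)(OOC(C)(C)OC)[C@@H](O)CO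
F8 | step 13 | (13R)-13-(2-methoxyprop-2-ylperoxy)-14-aldehyde | COC(=O)[C@]1(C)CCC[C@@]2(C)[C@H]1[C@@H](O[Si](CC)(CC)CC)C[C@@](C)(O[Si](CC)(CC)CC)[C@@H]2CC[C@@](C)(OOC(C)(C)OC)C=O
F9 | step 16 | (13R,14E,16S)-16-hydroxy-16-(trimethylsilylethynyl) compound | COC(=O)[C@]1(C)CCC[C@@]2(C)[C@H]1[C@@H](O[Si](CC)(CC)CC)C[C@@](C)(O[Si](CC)(CC)CC)[C@@H]2CC[C@@](C)(OOC(C)(C)OC)/C=C/[C@H](O)C#C[Si](C)(C)C
F10 | step 16 | (13R,14E,16S)-16-ethynyl-16-hydroxy compound | COC(=O)[C@]1(C)CCC[C@@]2(C)[C@H]1[C@@H](O[Si](CC)(CC)CC)C[C@@](C)(O[Si](CC)(CC)CC)[C@@H]2CC[C@@](C)(OOC(C)(C)OC)/C=C/[C@H](O)C#C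
F11 | step 16 | (13R,14E,16S)-16-hydroxy methyl ketone | COC(=O)[C@]1(C)CCC[C@@]2(C)[C@H]1[C@@H](O[Si](CC)(CC)CC)C[C@@](C)(O[Si](CC)(CC)CC)[C@@H]2CC[C@@](C)(OOC(C)(C)OC)/C=C/[C@H](O)C(C)=O
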